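## Structural features

The target 23 is an achiral macrocyclic bis(bibenzyl). Four benzene rings are tied into a 17-membered ring by two CH2CH2 bridges (ring A to ring D, ring B to ring C) and two diaryl ether oxygens (ring A to ring B, ring C to ring D). Ring A is 1,2,3-trioxygenated: its outer oxygen is the ether to ring B, the other two are free hydroxyls, and its ethano bridge lies para to the central oxygen; ring B is a para-phenylene. Ring C also carries three contiguous oxygens, but here the one next to the ethano bridge is the ether to ring D and the other two form the second catechol. Ring D is an ortho-phenylene whose other four carbons are unsubstituted CH. There is no stereocentre and no alkene, so no stereocentres stand next to each other; the selectivity problems are regiochemistry and telling six oxygens apart. The two catechols are oxidation-prone and are best unveiled last, and on the way an aryl bromide, a benzyl ether and an acid- and heat-sensitive alkynyl ether must be handled. The real difficulty lies in the two diaryl ethers, each at a flanked position (the ring C oxygen sits between a methoxy-bearing carbon and the chain-bearing carbon; the ring A ether carbon sits next to an oxygenated carbon), and in closing the large ring without oligomerization. The key step exploits ring D: its oxygen-bearing and chain-bearing carbons are neighbours and can be the two carbons of an alkyne already bonded to the ring C oxygen, while the four CH carbons can be C3 to C6 of an unsubstituted pyranone.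

## Logic of the disconnections

23 to 22: the four phenolic O–H bonds are traced back to O–CH3 bonds. The catechols are thereby carried in a form that survives base, organolithium, heat and copper. The gain is a robust, non-oxidizable macrocycle. The demand is a final ether cleavage that removes four methyl groups and leaves both diaryl ether bonds and the benzylic CH2 groups untouched.

22 to 21: the ring A carbon–oxygen bond of the ring A/ring B ether is cut, the oxygen staying on ring B. The ring B oxygen is an unhindered para-alkyl phenol and therefore the better nucleophile, and the ring A carbon becomes a bromide that is already present in 10. The macrocycle opens to a linear chain of four rings. The forward step must close a 17-membered ring by copper-mediated C–O coupling at a methoxy-flanked bromide, which requires high dilution and a single free hydroxyl.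

21 to 20: the ring B O–H is traced back to an O–benzyl bond. This mask must survive base, an alkyllithium and 130 °C, and must differ from the methyl ethers. The demand is a debenzylation that neither reduces the C–Br bond nor cleaves a methyl ether.

20 to 17 and 18: in ring D the two C–C bonds that join the CH=CH–CH=CH unit to the oxygen-bearing and the chain-bearing carbon are cut. Ring D disappears: its two substituted carbons become the alkyne of 17, and the four CH carbons become the diene of 18, whose remaining atoms leave as CO2. The hindered ring C–O–ring D ether no longer has to be made by arylation, and the A–D ethano bridge is set at the same time. The forward cycloaddition must be faster than any decomposition of the alkynyl ether.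

17 to 9 and 14: the bond between the alkyne carbon and the CH2CH2 chain is cut. 9 is a latent alkynyl anion (through 15 and 16) and 14 is a primary electrophile, so two fragments of similar size are joined late. The substitution must outrun elimination, and the bromide of 14 must never meet an alkyllithium, so metallation has to be complete before 14 is added.

9 to 6 and 7: the oxygen–vinyl carbon bond is cut. A two-carbon chloroalkene is small enough to reach the flanked phenoxide of 6, and it delivers both future ring D carbons in one operation. The demand is a mild base-mediated O-vinylation that stops at the dichlorovinyl ether.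

6 to 5, then to 2 and 3, then 2 to 1: the central C–C bond of the ring B–ring C bridge is cut by way of the alkene 5. 3 already has the correct oxygen pattern, with its free hydroxyl at the position that becomes the ether oxygen, and 1 carries the masked ring B oxygen. The olefination must tolerate the ortho hydroxyl, and the saturation must spare the benzyl ether.

14 to 13, 11 and 10: the C–O bond of the sulfonate, the terminal C–OH bond (anti-Markovnikov hydration of 11) and the vinyl C=C bond are cut in turn. This is a one-carbon homologation of an aldehyde that already has bromine and both oxygens in the right places. The demands are terminal regioselectivity in the hydroboration and cold, immediate use of 14.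

## Other disconnections considered

Alternative 1: Ring B is dissolved instead of ring D. The open-chain precursor A1 carries a buta-1,3-dien-2-yl ether on the outer ring A oxygen and a but-3-yn-2-one unit on ring C. An intramolecular (4+2) cycloaddition would form two C–C bonds and give the macrocyclic cyclohexa-1,4-diene ketone A2.
- In its favour: arene construction and macrocyclization are merged, no metal-mediated C–O ring closure is needed, and donor and acceptor are placed so that the electronically preferred para orientation is the one the tether requires.
- Against it here: A2 is two adjustments away from the skeleton (dehydrogenation of the diene ring to ring B, removal of the bridge carbonyl). The dienyl ether must be installed on an oxygen-flanked phenol and is prone to polymerize. The CH2 between ring C and the ynone is acidic and invites isomerization. The ring-closing cycloaddition must compete with intermolecular addition and so needs dilution. The ring C–O–ring D ether must still be made by arylating the hindered ring C phenol.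
- Comparison: on bond economy at the macrocycle, Alternative 1 is the better plan, since one event does what steps 9 and 11 do separately. After the key step both plans need three operations, so they are equal there. The chosen plan is better in that 20 leaves its key step at the correct oxidation level, the cycloaddition is intermolecular with an excess partner, and CO2 loss makes it irreversible. Neither plan has a stereochemical issue.

Alternative 2: The bond between ring A and its benzylic CH2 is cut. The precursor is the macrocyclic allyl aryl ether A3, in which the central ring A oxygen carries a 2-arylallyl group whose aryl is ring D. Heating would cause a [3,3] Claisen shift to an ortho carbon (both are blocked), then a [3,3] Cope shift to the para carbon and tautomerization to the phenol A4.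
- In its favour: the macrocycle would be closed earlier by a simple O-alkylation with an allylic electrophile, which is easier than the aryl C–O coupling of step 11 and a point on which this alternative is the better one. The central oxygen is released as the free hydroxyl that the target has, and the ring size (17) is the same before and after the shift.
- Against it here: A4 has one carbon too many; the exocyclic methylene must be cleaved oxidatively and the resulting benzylic ketone deoxygenated in the presence of electron-rich rings. The two consecutive shifts must occur with the allyl unit tied through its central carbon into the macrocycle, and whether the ortho and then the para carbon can be reached is uncertain. Both diaryl ethers must first be made by arylation, including the hindered ring C oxygen.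
- Comparison: both plans rest on a thermal pericyclic key step and neither has a stereocentre, so they are equal in mechanism type and stereochemistry. The chosen plan keeps every carbon it introduces and is shorter overall.

Alternative 3: Ring A itself is built. Irradiation of the diazo ketone A5 triggers a Wolff rearrangement; the resulting ketene adds to di-tert-butoxyethyne A6, and four-electron ring opening followed by six-electron ring closure would give the phenol A7 with three new C–C bonds.
- In its favour: the three ring A oxygens emerge differentiated (one free hydroxyl for the later ether closure, two acid-labile tert-butyl ethers), which the chosen plan does not achieve on ring A. The electrophile for the macrocyclization would be an unhindered para-bromide on ring B, better than the methoxy-flanked bromide of 21, although the nucleophile would then be the hindered ring A phenol. After the key step only two operations remain, against three in the chosen plan, so Alternative 3 is better on that count.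
- Against it here: A5 needs a multi-step preparation and can react with its own alkene. A6 is not a stock chemical and is thermally fragile. Ultraviolet light in the presence of an aryl bromide risks C–Br homolysis. The hindered ring C–O–ring D ether must still be made by arylation. Ring A is the one ring that can be bought with the right substitution pattern (10).
- Comparison: both are pericyclic arene syntheses without stereochemical issues and are equal in that respect. The chosen plan builds the ring that has no spare substituents and uses a purchasable diene, so it is clearly shorter before the key step.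

Key step: step 9

Remark: 17 and 20 map atom for atom onto 23 (17-membered ring, ring A bromide at the carbon that becomes the ether carbon), so no structural correction is needed; the 17-membered ring is taken to be conformationally mobile, so no stereocontrol is required.

## Route

Step 1
Reactants: 1 4-(benzyloxy)benzyl chloride
Product: 2 [4-(benzyloxy)benzyl]triphenylphosphonium chloride
Conditions: PPh3, toluene, reflux
Reagents that add atoms: triphenylphosphine, c1ccc(cc1)P(c1ccccc1)c1ccccc1
Why: SN2 quaternization of a benzylic chloride by a phosphine; the salt should precipitate and need no chromatography.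

Step 2
Reactants: 2 [4-(benzyloxy)benzyl]triphenylphosphonium chloride; 3 2-hydroxy-3,4-dimethoxybenzaldehyde
Product: 5 6-{2-[4-(benzyloxy)phenyl]ethenyl}-2,3-dimethoxyphenol (mixture of E and Z isomers), via ylide 4 (not isolated)
Conditions: KOtBu (2.3 equiv), THF, 0 °C to 60 °C
Reagents that add atoms: none
Why: Wittig olefination with a semistabilized benzylic ylide; one equivalent of base is consumed by the phenol and the ylide should still add to the phenoxide aldehyde on warming; the alkene geometry is irrelevant because step 3 saturates it.

Step 3
Reactants: 5 6-{2-[4-(benzyloxy)phenyl]ethenyl}-2,3-dimethoxyphenol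
Product: 6 6-{2-[4-(benzyloxy)phenyl]ethyl}-2,3-dimethoxyphenol
Conditions: TsNHNH2, NaOAc, THF/H2O, reflux
Reagents that add atoms: none
Why: Diimide reduction (concerted syn transfer of H2 from HN=NH generated in the flask) saturates both alkene isomers and, unlike catalytic hydrogenation, leaves the benzyl ether intact.

Step 4
Reactants: 6 6-{2-[4-(benzyloxy)phenyl]ethyl}-2,3-dimethoxyphenol; 7 trichloroethylene
Product: 9 1-{2-[4-(benzyloxy)phenyl]ethyl}-2-{[(E)-1,2-dichloroethenyl]oxy}-3,4-dimethoxybenzene, via dichloroacetylene 8 (not isolated)
Conditions: K2CO3, DMF, 70 °C, dilute, vented to a scrubber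
Reagents that add atoms: none
Why: Base removes HCl from 7 to give transient 8, to which the phenoxide of 6 adds with anti protonation (net vinylic substitution by addition–elimination, the known route from phenols to aryl 1,2-dichlorovinyl ethers); the two-carbon electrophile is small enough for the flanked oxygen, and 8 is kept dilute and never isolated for safety.

Step 5
Reactants: 10 3-bromo-4,5-dimethoxybenzaldehyde
Product: 11 1-bromo-5-ethenyl-2,3-dimethoxybenzene
Conditions: Ph3PCH3Br, KOtBu, THF, 0 °C to rt
Reagents that add atoms: methyltriphenylphosphonium bromide, [Br-].C[P+](c1ccccc1)(c1ccccc1)c1ccccc1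
Why: Wittig methylenation of an aromatic aldehyde; the aryl bromide and methyl ethers are inert to the non-stabilized ylide.

Step 6
Reactants: 11 1-bromo-5-ethenyl-2,3-dimethoxybenzene
Product: 13 2-(3-bromo-4,5-dimethoxyphenyl)ethanol, via alkylborane 12 (not isolated)
Conditions: 9-BBN, THF, 0 °C to rt; then NaOH, H2O2, 0 °C
Reagents that add atoms: hydrogen peroxide, OO
Why: Hydroboration–oxidation; the bulky borane places boron on the terminal carbon of the styrene, and oxidation with retention gives the primary alcohol without touching the C–Br bond.

Step 7
Reactants: 13 2-(3-bromo-4,5-dimethoxyphenyl)ethanol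
Product: 14 2-(3-bromo-4,5-dimethoxyphenyl)ethyl trifluoromethanesulfonate
Conditions: Tf2O, 2,6-lutidine, CH2Cl2, −78 °C; cold filtration through silica, used at once
Reagents that add atoms: trifluoromethanesulfonic anhydride, O=S(=O)(OS(=O)(=O)C(F)(F)F)C(F)(F)F
Why: O-sulfonylation of a primary alcohol with a hindered pyridine base; the product is kept cold and used immediately to avoid aryl-assisted ionization.

Step 8
Reactants: 9 1-{2-[4-(benzyloxy)phenyl]ethyl}-2-{[(E)-1,2-dichloroethenyl]oxy}-3,4-dimethoxybenzene; 14 2-(3-bromo-4,5-dimethoxyphenyl)ethyl trifluoromethanesulfonate
Product: 17 1-{2-[4-(benzyloxy)phenyl]ethyl}-2-{[4-(3-bromo-4,5-dimethoxyphenyl)but-1-yn-1-yl]oxy}-3,4-dimethoxybenzene, via chloroalkynyl ether 15 (not isolated), via lithium alkynyl ether 16 (not isolated)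
Conditions: n-BuLi (2.05 equiv, titrated), THF, −78 °C; then 14, −78 °C to 0 °C; work-up and chromatography on Et3N-deactivated silica
Reagents that add atoms: none
Why: Vinylic deprotonation and loss of LiCl give 15, lithium–chlorine exchange gives 16, and the acetylide is alkylated by the primary triflate in an SN2 step (the known dichlorovinyl ether route to alkynyl ethers, followed by acetylide alkylation); the alkyllithium is consumed before the bromide-bearing electrophile is added, so the C–Br bond is not exchanged.

Step 9
Reactants: 17 1-{2-[4-(benzyloxy)phenyl]ethyl}-2-{[4-(3-bromo-4,5-dimethoxyphenyl)but-1-yn-1-yl]oxy}-3,4-dimethoxybenzene; 18 2H-pyran-2-one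
Product: 20 1-{2-[4-(benzyloxy)phenyl]ethyl}-2-{2-[2-(3-bromo-4,5-dimethoxyphenyl)ethyl]phenoxy}-3,4-dimethoxybenzene, via bridged lactone 19 (not isolated)
Conditions: 18 (5 equiv), BHT (cat.), toluene, 130 °C, sealed base-washed tube, argon
Reagents that add atoms: none
Why: The C3–C6 diene of 18 is electron-poor and the C≡C of 17 is raised in energy by the aryloxy oxygen, so a concerted, suprafacial inverse-demand (4+2) addition is expected on heating, the alkyl-bearing (nucleophilic) alkyne carbon bonding to C6 and the oxygen-bearing carbon to C3 of 18 to give 19. 19 is a 2-oxabicyclo[2.2.2]octadienone that undergoes cycloreversion at the reaction temperature, expelling its O–C(=O) bridge as CO2 and leaving ring D aromatic, which makes the sequence irreversible. The closest known reaction type is the thermal pyranone–alkyne Diels–Alder and retro-Diels–Alder benzannulation, practised with ynamines and alkynyl ethers. Ring D is therefore closed not by a tether cyclization but by an intermolecular two-bond cycloaddition that forms the six-membered ring in one event, followed by extrusion. No stereocentre remains: the two bridgehead centres of 19 are fixed relative to each other by the bicycle and both become sp2 carbons in 20. Regiochemistry needs no control, because 18 is unsubstituted and either orientation of the alkyne leads to the same ortho-disubstituted ring. The selectivity that matters is chemoselectivity, cycloaddition against loss of the alkynyl ether: the O-aryl group offers no β-hydrogen for a retro-ene path to a ketene, both ortho positions of ring C are substituted so a [3,3] shift into ring C cannot end in rearomatization, and excess 18 in a dry, neutral, base-washed vessel keeps the bimolecular step fast and suppresses acid-catalysed hydration. The aryl bromide, the benzyl ether and the methyl ethers are inert to these neutral thermal conditions.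

Step 10
Reactants: 20 1-{2-[4-(benzyloxy)phenyl]ethyl}-2-{2-[2-(3-bromo-4,5-dimethoxyphenyl)ethyl]phenoxy}-3,4-dimethoxybenzene
Product: 21 4-{2-[2-(2-{2-(3-bromo-4,5-dimethoxyphenyl)ethyl}phenoxy)-3,4-dimethoxyphenyl]ethyl}phenol
Conditions: BCl3, pentamethylbenzene, CH2Cl2, −78 °C; MeOH quench
Reagents that add atoms: none
Why: Lewis-acid debenzylation with a non-basic cation scavenger; boron activates the benzyl ether oxygen and the benzyl cation is trapped by pentamethylbenzene in a Friedel–Crafts step, while at −78 °C methyl ethers, diaryl ethers and the C–Br bond (which hydrogenolysis would endanger) should be untouched.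

Step 11
Reactants: 21 4-{2-[2-(2-{2-(3-bromo-4,5-dimethoxyphenyl)ethyl}phenoxy)-3,4-dimethoxyphenyl]ethyl}phenol
Product: 22 tetra-O-methyl ether of the target, the 17-membered macrocycle in which the ring B oxygen is bonded to the former C–Br carbon of ring A
Conditions: CuI (cat.), N,N-dimethylglycine, Cs2CO3, 1,4-dioxane, 105 °C, syringe-pump addition to about 2 mM
Reagents that add atoms: none
Why: Intramolecular Ullmann diaryl ether synthesis; the caesium phenoxide of ring B binds monovalent copper, the ring A C–Br bond is activated and C–O reductive elimination closes the 17-membered ring, with high dilution favouring cyclization and every other oxygen masked as a methyl ether so that only one nucleophile is present.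

Step 12
Reactants: 22 tetra-O-methyl ether of the target
Product: 23 the target, the 17-membered bis(bibenzyl) with two catechol units (rings A and C)
Conditions: BBr3, CH2Cl2, −78 °C to rt; then H2O, Na2S2O4 wash, argon
Reagents that add atoms: none
Why: BBr3 demethylation (bromide attacks the methyl group of each boron-complexed aryl methyl ether in an SN2 step); diaryl ethers have no sp3 carbon on oxygen and are not cleaved, and a reductive, oxygen-free work-up protects the catechols.

## Compound list

1 | 4-(benzyloxy)benzyl chloride | ClCc1ccc(OCc2ccccc2)cc1 | starting material
2 | [4-(benzyloxy)benzyl]triphenylphosphonium chloride | [Cl-].c1ccc(cc1)[P+](Cc1ccc(OCc2ccccc2)cc1)(c1ccccc1)c1ccccc1 | intermediate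
3 | 2-hydroxy-3,4-dimethoxybenzaldehyde | COc1ccc(C=O)c(O)c1OC | starting material
4 | [4-(benzyloxy)benzylidene]triphenylphosphorane (ylide, not isolated) | c1ccc(cc1)P(=Cc1ccc(OCc2ccccc2)cc1)(c1ccccc1)c1ccccc1 | intermediate
5 | 6-{2-[4-(benzyloxy)phenyl]ethenyl}-2,3-dimethoxyphenol (E/Z mixture, geometry not specified) | COc1ccc(C=Cc2ccc(OCc3ccccc3)cc2)c(O)c1OC | intermediate
6 | 6-{2-[4-(benzyloxy)phenyl]ethyl}-2,3-dimethoxyphenol | COc1ccc(CCc2ccc(OCc3ccccc3)cc2)c(O)c1OC | intermediate
7 | trichloroethylene | ClC=C(Cl)Cl | starting material
8 | dichloroacetylene (not isolated) | ClC#CCl | intermediate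
9 | 1-{2-[4-(benzyloxy)phenyl]ethyl}-2-{[(E)-1,2-dichloroethenyl]oxy}-3,4-dimethoxybenzene | COc1ccc(CCc2ccc(OCc3ccccc3)cc2)c(O/C(Cl)=C\Cl)c1OC | intermediate
10 | 3-bromo-4,5-dimethoxybenzaldehyde | COc1cc(C=O)cc(Br)c1OC | starting material
11 | 1-bromo-5-ethenyl-2,3-dimethoxybenzene | COc1cc(C=C)cc(Br)c1OC | intermediate
12 | 9-[2-(3-bromo-4,5-dimethoxyphenyl)ethyl]-9-borabicyclo[3.3.1]nonane (not isolated) | COc1cc(CCB2C3CCCC2CCC3)cc(Br)c1OC | intermediate
13 | 2-(3-bromo-4,5-dimethoxyphenyl)ethanol | COc1cc(CCO)cc(Br)c1OC | intermediate
14 | 2-(3-bromo-4,5-dimethoxyphenyl)ethyl trifluoromethanesulfonate | COc1cc(CCOS(=O)(=O)C(F)(F)F)cc(Br)c1OC | intermediate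
15 | 1-{2-[4-(benzyloxy)phenyl]ethyl}-2-[(chloroethynyl)oxy]-3,4-dimethoxybenzene (not isolated) | COc1ccc(CCc2ccc(OCc3ccccc3)cc2)c(OC#CCl)c1OC | intermediate
16 | lithium alkynyl ether: lithio derivative of the aryloxyethyne from 9 (not isolated) | COc1ccc(CCc2ccc(OCc3ccccc3)cc2)c(OC#C[Li])c1OC | intermediate
17 | 1-{2-[4-(benzyloxy)phenyl]ethyl}-2-{[4-(3-bromo-4,5-dimethoxyphenyl)but-1-yn-1-yl]oxy}-3,4-dimethoxybenzene | COc1ccc(CCc2ccc(OCc3ccccc3)cc2)c(OC#CCCc2cc(Br)c(OC)c(OC)c2)c1OC | intermediate
18 | 2H-pyran-2-one | O=C1C=CC=CO1 | starting material
19 | racemic 2-oxabicyclo[2.2.2]octa-5,7-dien-3-one with the ring C aryloxy group on C8 and the 2-(3-bromo-4,5-dimethoxyphenyl)ethyl group on C7 (not isolated; bridgeheads fixed by the bicycle) | O=C1OC2C=CC1C(Oc1c(CCc3ccc(OCc4ccccc4)cc3)ccc(OC)c1OC)=C2CCc1cc(Br)c(OC)c(OC)c1 | intermediate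
20 | 1-{2-[4-(benzyloxy)phenyl]ethyl}-2-{2-[2-(3-bromo-4,5-dimethoxyphenyl)ethyl]phenoxy}-3,4-dimethoxybenzene | COc1ccc(CCc2ccc(OCc3ccccc3)cc2)c(Oc2ccccc2CCc2cc(Br)c(OC)c(OC)c2)c1OC | intermediate
21 | 4-{2-[2-(2-{2-(3-bromo-4,5-dimethoxyphenyl)ethyl}phenoxy)-3,4-dimethoxyphenyl]ethyl}phenol | COc1ccc(CCc2ccc(O)cc2)c(Oc2ccccc2CCc2cc(Br)c(OC)c(OC)c2)c1OC | intermediate
22 | tetra-O-methyl ether of the target (17-membered macrocycle, two OMe on ring A, two on ring C) | COc1cc2cc(c1OC)Oc1ccc(cc1)CCc1ccc(OC)c(OC)c1Oc1ccccc1CC2 | intermediate
23 | CNP0114693.0, macrocyclic bis(bibenzyl) tetraphenol (achiral) | Oc1cc2cc(c1O)Oc1ccc(cc1)CCc1ccc(O)c(O)c1Oc1ccccc1CC2 | target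

## Step count and risks

Total: 12 steps. Longest linear sequence: 9 steps (steps 1, 2, 3, 4, 8, 9, 10, 11, 12); the ring A branch (steps 5 to 7) joins at step 8.

Step 9 (key step). The most likely failure is that thermal or trace-acid decomposition of the alkynyl ether (hydration, oligomerization, rearrangement) outpaces a sluggish cycloaddition, because the unsubstituted pyranone is only moderately electron-poor. The fallback gives up the ring D construction and arylates the hindered phenol with an activated fluoroarene. It sets out from 6 (and 10) and returns at 20. SNAr of 6 with 2-fluorobenzaldehyde (K2CO3, DMA, 120 °C) would give 2-(6-{2-[4-(benzyloxy)phenyl]ethyl}-2,3-dimethoxyphenoxy)benzaldehyde F1. In parallel, 10 would be reduced (NaBH4, MeOH) to (3-bromo-4,5-dimethoxyphenyl)methanol F2 and converted with PPh3·HBr (MeCN, reflux) into (3-bromo-4,5-dimethoxybenzyl)triphenylphosphonium bromide F3. Wittig coupling of F3 with F1 (KOtBu, THF) would give the stilbene 1-{2-[4-(benzyloxy)phenyl]ethyl}-2-{2-[2-(3-bromo-4,5-dimethoxyphenyl)ethenyl]phenoxy}-3,4-dimethoxybenzene F4 as an E/Z mixture, and diimide reduction (TsNHNH2, NaOAc) would give 20 with the C–Br and benzyl ether intact.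

Step 8. Substitution at the phenethyl triflate may lose to E2 elimination, aryl-assisted ionization or proton transfer, and the alkynyl ether may hydrate on acidic work-up. The fallback replaces the ionization-prone sulfonate by a soft halide under dipolar activation. It sets out from 13 and returns at 17. Appel iodination (I2, PPh3, imidazole, CH2Cl2) would give 1-bromo-5-(2-iodoethyl)-2,3-dimethoxybenzene F5, which would alkylate 16 (generated from 9 as in step 8) in THF/DMPU at −78 °C to rt. If this also fails, the fallback described for step 9 bypasses 17 altogether.

Step 11. Intermolecular oligomerization and reductive loss of bromine may compete with slow copper activation of the methoxy-flanked, electron-rich C–Br bond. The fallback changes the coupling to an oxidative one at room temperature. It sets out from 21 and returns at 22. Miyaura borylation (B2pin2, Pd(dppf)Cl2, KOAc, dioxane, 90 °C) would give the phenol pinacol boronate 4-{2-[2-(2-{2-[3,4-dimethoxy-5-(4,4,5,5-tetramethyl-1,3,2-dioxaborolan-2-yl)phenyl]ethyl}phenoxy)-3,4-dimethoxyphenyl]ethyl}phenol F6. Cleavage of the pinacol ester (NaIO4, NH4OAc, acetone/H2O) would give the boronic acid [5-(2-{2-[6-(2-(4-hydroxyphenyl)ethyl)-2,3-dimethoxyphenoxy]phenyl}ethyl)-2,3-dimethoxyphenyl]boronic acid F7. An intramolecular Chan–Lam coupling (catalytic Cu(OAc)2, pyridine, O2, 4 Å molecular sieves, CH2Cl2, rt, high dilution) would close the ring to 22.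

Step 2. Olefination may stall because the ortho phenoxide deactivates the aldehyde and consumes base. The fallback masks the oxygen first with the group it must carry anyway, at no cost in steps. It sets out from 3 and returns at 9. Treatment of 3 with 7 (K2CO3, DMF, 70 °C) would give 2-{[(E)-1,2-dichloroethenyl]oxy}-3,4-dimethoxybenzaldehyde F8. Wittig reaction with ylide 4 (from 2 and one equivalent of KOtBu) would give the stilbene 1-{2-[4-(benzyloxy)phenyl]ethenyl}-2-{[(E)-1,2-dichloroethenyl]oxy}-3,4-dimethoxybenzene F9. Diimide should reduce the disubstituted stilbene alkene of F9 in preference to the chlorinated enol ether and give 9.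

## Further compounds

F1 | step 9 | 2-(6-{2-[4-(benzyloxy)phenyl]ethyl}-2,3-dimethoxyphenoxy)benzaldehyde | COc1ccc(CCc2ccc(OCc3ccccc3)cc2)c(Oc2ccccc2C=O)c1OC
F2 | step 9 | (3-bromo-4,5-dimethoxyphenyl)methanol | COc1cc(CO)cc(Br)c1OC
F3 | step 9 | (3-bromo-4,5-dimethoxybenzyl)triphenylphosphonium bromide | [Br-].COc1cc(C[P+](c2ccccc2)(c2ccccc2)c2ccccc2)cc(Br)c1OC
F4 | step 9 | 1-{2-[4-(benzyloxy)phenyl]ethyl}-2-{2-[2-(3-bromo-4,5-dimethoxyphenyl)ethenyl]phenoxy}-3,4-dimethoxybenzene (E/Z mixture) | COc1ccc(CCc2ccc(OCc3ccccc3)cc2)c(Oc2ccccc2C=Cc2cc(Br)c(OC)c(OC)c2)c1OC
F5 | step 8 | 1-bromo-5-(2-iodoethyl)-2,3-dimethoxybenzene | COc1cc(CCI)cc(Br)c1OC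
F6 | step 11 | phenol pinacol boronate (Bpin in place of Br of 21) | COc1ccc(CCc2ccc(O)cc2)c(Oc2ccccc2CCc2cc(B3OC(C)(C)C(C)(C)O3)c(OC)c(OC)c2)c1OC
F7 | step 11 | phenol boronic acid (B(OH)2 in place of Br of 21) | COc1ccc(CCc2ccc(O)cc2)c(Oc2ccccc2CCc2cc(B(O)O)c(OC)c(OC)c2)c1OC
F8 | step 2 | 2-{[(E)-1,2-dichloroethenyl]oxy}-3,4-dimethoxybenzaldehyde | COc1ccc(C=O)c(O/C(Cl)=C\Cl)c1OC
F9 | step 2 | 1-{2-[4-(benzyloxy)phenyl]ethenyl}-2-{[(E)-1,2-dichloroethenyl]oxy}-3,4-dimethoxybenzene (E/Z mixture at the stilbene) | COc1ccc(C=Cc2ccc(OCc3ccccc3)cc2)c(O/C(Cl)=C\Cl)c1OC
A1 | alternative 1 | 1-{2-[2-(2-{3-(buta-1,3-dien-2-yloxy)-4,5-dimethoxyphenyl}ethyl)phenoxy]-3,4-dimethoxyphenyl}but-3-yn-2-one | C=CC(=C)Oc1cc(CCc2ccccc2Oc2c(CC(=O)C#C)ccc(OC)c2OC)cc(OC)c1OC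
A2 | alternative 1 | macrocyclic cyclohexa-1,4-diene ketone (ring B as its dihydro form, B–C bridge as CH2C(=O)) | COc1cc2cc(c1OC)OC1=CCC(=CC1)C(=O)Cc1ccc(OC)c(OC)c1Oc1ccccc1CC2
A3 | alternative 2 | macrocyclic 2-arylallyl ether of the central ring A oxygen | C=C1COc2c(OC)cccc2Oc2ccc(cc2)CCc2ccc(OC)c(OC)c2Oc2ccccc21
A4 | alternative 2 | macrocyclic phenol with exocyclic methylene on the A–D bridge | C=C1Cc2cc(OC)c(O)c(c2)Oc2ccc(cc2)CCc2ccc(OC)c(OC)c2Oc2ccccc21
A5 | alternative 3 | 5-(2-{6-[2-(4-bromophenyl)ethyl]-2,3-dimethoxyphenoxy}phenyl)-1-diazo-3-methylidenepentan-2-one | [N-]=[N+]=CC(=O)C(=C)CCc1ccccc1Oc1c(CCc2ccc(Br)cc2)ccc(OC)c1OC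
A6 | alternative 3 | di-tert-butoxyethyne | CC(C)(C)OC#COC(C)(C)C
A7 | alternative 3 | ring A phenol with two tert-butyl ethers (2,3-di-tert-butoxy-5-alkylphenol) | Oc1cc(CCc2ccccc2Oc2c(CCc3ccc(Br)cc3)ccc(OC)c2OC)cc(OC(C)(C)C)c1OC(C)(C)C
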